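Start from the slowness of the coupling, and measure it against what else the coupling partner can do in these flasks.

all flasks: time 2.5 min
- beta: substrate 0.047 M (fed, over 1.0 min); coupling partner 0.0705 M; the addition at 40 °C, then warmed to 80 °C; the feed brings no volume worth counting
- alpha: substrate 0.047 M; coupling partner 0.0705 M; everything together at the start at 40 °C, warmed to 80 °C at 1.0 min
- zeta: substrate 0.047 M; coupling partner 0.0705 M (fed, over 1.0 min); all else is in the flask from the start; the feed brings no volume worth counting; temperature 80 °C
- gamma: substrate 0.047 M; coupling partner 0.0705 M; everything together at the start; temperature 80 °C
- epsilon: substrate 0.047 M (fed, over 6.0 s); coupling partner 0.0705 M; all else is in the flask from the start; the feed brings no volume worth counting; temperature 80 °C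
- delta: substrate 0.047 M; coupling partner 0.0705 M (in portions, 3, over 1.0 min); first portion at the start, last at 1.0 min; temperature 80 °C

    coupling partner → decomposed reagent (k1 = 0.051 /s, Ea1 = 104 kJ/mol)
    crystals ⇌ target, rate k2*(cs2 - [target]) while solid is left; crystals form when [target] > cs2 (cs2 = 19 mM, k2 = 0.10 /s)
    substrate + coupling partner → target, rate k3*[substrate]^2*[coupling partner] (k3 = 1.7 /M²/s, Ea3 = 36.0 kJ/mol)
    2 coupling partner → self-condensation product (k4 = 0.067 /M/s, Ea4 = 60.0 kJ/mol)
    (constants at 80 °C)

- what is said of target includes crystals
- a doubled species enters its step squared and goes two at a time
- crystals is a solid; its amount is given per volume of the solution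
- the constants hold at 80 °C; other temperatures follow from the activation energies

* the flask with the highest amount of target, in percent of the substrate charged ("all alike" if they lie within 1.5 percentage points) (beta / alpha / zeta / gamma / epsilon / delta / all alike)
* final target, as a percentage of the substrate charged, in beta
* final target, as a percentage of the substrate charged, in alpha
* final target, as a percentage of the substrate charged, in zeta
* final target, as a percentage of the substrate charged, in gamma
* final target, as a percentage of the substrate charged, in epsilon
* final target, as a percentage of the substrate charged, in delta

Set up the half-lives of the coupling partner at 80 °C in gamma, taking each step alone at the charges, and count how many fit into the run of 2.5 min.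

| Step alone | Half-life | Half-lives in the run |
|---|---|---|
| decomposition | 0.23 min | 11.0 |
| self-condensation | 1.76 min | 1.42 |
| coupling | 3.1 min | 0.806 |

Read the first row: decomposition alone leaves 0.0476% of the coupling partner by the end. So expect the coupling partner to be the limiting reagent in gamma, though it is charged in excess.

Read the last row against it: the coupling half-life is longer than the decomposition half-life, so expect the coupling to take a share of the coupling partner.

Name that share. The capture share f is the fraction of coupling partner that enters target rather than decomposing: f = k_c/(k_c + k_d), where k_c is the pseudo-first-order constant, k3 times [substrate] squared, and k_d is the decomposition constant. At the charged substrate and 80 °C, f is 6.86%. Multiply by the charge ratio and reckon 10.3% of the substrate charged for gamma.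

The middle row takes from the same coupling partner, though it slows as the coupling partner falls, so commit to a little under that figure for gamma.

Now go cold. At the start of alpha, decomposition uses coupling partner at 0.71 of the coupling rate, so f there is 58.6%, higher than in the hot flask. Expect alpha on top and beta below it, since f follows the square of a substrate still being fed. Expect epsilon under gamma, since 0.441 half-lives of decomposition pass during its feed. This reckoning gives no figure for the cold minute, so stop here.

The forecast names alpha, with 13.1% there, 10% in beta, 9% in zeta, 8.9% in delta, 8.7% in gamma and 7.1% in epsilon, holding that “the minute at 40 °C with substrate fully present gives alpha the most target”. Its gamma lies below the reckoned 10.3%.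

The simulation gives alpha as highest, with 13.2%, then 9.87% in beta, 9.06% in zeta, 9.06% in delta, 8.71% in gamma and 7.12% in epsilon; each forecast figure holds within tolerance.

At 2.5 min the coupling partner in alpha stands at 0.603% of its charge and the substrate at 87%, and ten times the time takes target from 13.2% to 13.3%, a gain of 0.100 percentage points. Epsilon reads 7.12% at 2.5 min and 7.12% at 25.0 min. Gamma's result is 84.6% of what f gave. The answer for alpha moves by 5 points at a coupling partner of 0.0404 M or 0.106 M, or at a substrate of 0.0265 M or 0.0745 M, each amount moved with the other and the time held.

Take the neighbour of alpha with 0.012 M of substrate. Hot, f falls to 0.478%, and 5.88 equiv of coupling partner turn that into 2.81%, before any gain from the cold minute. The run gives 3.95%, more than that hot figure, with 96% of the substrate left and 0.79% of the coupling partner.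

The constants used here were set for the occasion; the rest is arithmetic.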